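Counted by the E in it, one J as two, the charge is a fixed sum in a closed flask, so a falling J percentage means J passing into other forms.

| flask | E | remark | time |
|---|---|---|---|
| autumn | 0.30 M | run made earlier |  |
| noon | 0.20 M | run made earlier |  |
| dusk | 0.45 M | run made earlier |  |
| Sunday's | 0.30 M | one stirred flow tank at steady state, fed with the mixture as stated, mean residence time 15 min |  |
| Friday's | 0.30 M | a closed flask charged with all of it at once and left for 15 min | 15 min |

- autumn (time / min: J / %): 0.500: 34.9; 1.33: 52.6; 2.50: 54.9; 4.00: 49.6; 5.00: 44.8; 8.00: 31.9; 10.0: 25.3
- noon (time / min: J / %): 0.667: 31.1; 1.00: 39.7; 1.50: 45.5; 2.50: 49.5; 4.00: 46.7; 6.00: 38.5; 10.0: 25.3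
- dusk (time / min: J / %): 1.33: 60.3; 2.50: 59.3; 4.00: 51.1; 5.00: 45.5; 6.00: 40.3; 8.00: 30.3; 10.0: 24.5

(each reading ± 0.5 percentage points)

- a species is counted by the E in it: one J counts as two
- the stated concentrations are those of everything mixed, before any reaction; amounts are the same in each set-up
- the earlier runs were made in a closed, stirred flask

* the set-up with the highest amount of J at the outlet or at the end, in percent of the E put in ("none" if the first two lie within 2 percentage points) (Sunday's / Friday's / none)
* amount of J at the outlet or at the end, in percent of the E put in, Sunday's
* amount of J at the outlet or at the end, in percent of the E put in, Friday's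

The autumn run has the charge of both new vessels. Its J reading peaks near 2.50 min, earlier than 15 min, and then falls from 44.8 % to 25.3 % between 5.00 min and 10.0 min, which reads as a loss constant of 0.114 /min. Multiplied by 15 min, it gives 1.71 as the number of J lifetimes spent in the vessel, for the tank the Damköhler number.

Because the autumn J reading peaks earlier than the stay ends, my own reckoning treats most of the stay as loss. Of the J formed, Friday's closed flask keeps the share exponential of minus n, 18.1 %, while Sunday's tank, where formation balances loss plus outflow, keeps one part in one plus n, 36.9 %, a larger share. For equal J formed, the tank should therefore hold 2.05 times the flask's J. Running the autumn tail on gives Friday's 14.3 %.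

The forecast, reading “first-order loss of J”, names Sunday's, with 19 % for Sunday's and 14.5 % for Friday's, a smaller ratio of 1.31 than mine.

The flasks give 23.6 % for Sunday's and 13.9 % for Friday's, so Sunday's leads.

    E → Z (k = 1.20 × 10⁻⁵ /s)
    2 E ⇌ J (K = 37.0 /M, k = 0.0330 /M/s)
    J → G (k = 0.00250 /s)

By that step alone, J passes into G with a half-life of 4.6 min, far shorter than the 16 h of E passing into Z alone, and shorter than 15 min. Sunday's tank holds 1.70 times Friday's J, against the 2.05 reckoned from n = 1.71. Carried to a closed flask charged as in the noon run, the same constant takes the last reading of 25.3 % to 14.3 % at 15 min, and that flask holds 14.6 %.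

Readings and results are calculated with constants of no real substance; the scatter is artificial.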